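**Assumption:** C‑n labels use the longipinane numbering of the target (C‑1 ketone, C‑2=C‑3 alkene, C‑4/C‑11 bridgeheads, C‑5/C‑10 one‑carbon bridges, C‑6 CMe2, C‑7/C‑8/C‑9 ester carbons); reagents named without a number are purchased. The route is a paper design and has not been run.

## Retrosynthetic overview

1. Target 27 ⇐ triol 25 (three angelate esters last) ⇐ tricyclic vinylogous ester 23 by methyl addition and carbonyl transposition (C‑3 methyl, C‑1 ketone).
2. Cyclobutane (third ring) ⇐ C‑4–C‑5 bond by intramolecular α′‑enolate alkylation of mesylate 22.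
3. Seven‑membered ring (second ring) ⇐ C‑11–C‑5 bond by a group‑selective Mukaiyama aldol cyclisation of the mirror‑symmetric bis(enol ether) aldehyde 16, steered by the C‑9 stereocentre.
4. C‑7/C‑8/C‑9 triad ⇐ zinc–ProPhenol syn‑aldol of hydroxy ketone 7 with aldehyde 11, then chelation‑controlled ketone reduction.
5. Six‑membered ring (first ring, with the C‑10 quaternary methyl) ⇐ Birch reductive methylation of 3,5‑dimethoxybenzoic acid.

## Route

Step 1
Reactants: 1 3,5-dimethoxybenzoic acid; 2 iodomethane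
Product: 3 3,5-dimethoxy-1-methylcyclohexa-2,5-diene-1-carboxylic acid
Conditions: Li (2.5 equiv), NH3(l)/THF, −78 °C; then MeI, −78 → −33 °C; aq. NH4Cl, extraction at pH 5, 0 °C
Reagents that add atoms: iodomethane, CI
Why: Birch reduction of the benzoate gives the carboxylate‑stabilised cyclohexadienyl anion flanked by the two methoxy‑bearing double bonds, which is methylated at the ipso carbon (Birch reductive alkylation); the product has a mirror plane through C‑10 and C‑2, so no stereocentre is set.

Step 2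
Reactants: 3 3,5-dimethoxy-1-methylcyclohexa-2,5-diene-1-carboxylic acid; 4 methyllithium
Product: 5 1-(3,5-dimethoxy-1-methylcyclohexa-2,5-dien-1-yl)ethan-1-one
Conditions: MeLi (2.2 equiv), Et2O/THF, 0 °C; aq. NH4Cl, 0 °C
Reagents that add atoms: methyllithium, [Li]C
Why: Two equivalents of MeLi convert the hindered acid into the dilithio gem‑diolate, which collapses to the methyl ketone on buffered work‑up (organolithium addition to a carboxylate); the enol ethers are inert to base.

Step 3
Reactants: 5 1-(3,5-dimethoxy-1-methylcyclohexa-2,5-dien-1-yl)ethan-1-one; 6 3-phenyl-2-(phenylsulfonyl)oxaziridine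
Product: 7 1-(3,5-dimethoxy-1-methylcyclohexa-2,5-dien-1-yl)-2-hydroxyethan-1-one
Conditions: KN(SiMe3)2, THF, −78 °C; then 6, −78 °C; aq. NH4Cl
Reagents that add atoms: 3-phenyl-2-(phenylsulfonyl)oxaziridine, O=S(=O)(N1OC1c1ccccc1)c1ccccc1
Why: The only enolisable position gives the potassium enolate, which is hydroxylated by the N‑sulfonyloxaziridine (Davis enolate oxidation) at a temperature where the neutral enol ethers do not react; no stereocentre is formed.

Step 4
Reactants: 8 methyl 3-hydroxy-2,2-dimethylpropanoate; 9 N,O-dimethylhydroxylamine hydrochloride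
Product: 10 3-hydroxy-N-methoxy-N,2,2-trimethylpropanamide
Conditions: i-PrMgCl (3.3 equiv), THF, −20 → 0 °C; aq. NH4Cl
Reagents that add atoms: N,O-dimethylhydroxylamine hydrochloride, Cl.CNOC
Why: The magnesium amide of N,O‑dimethylhydroxylamine converts the methyl ester directly into the Weinreb amide while the hydroxyl is carried as its magnesium alkoxide (Weinreb amidation).

Step 5
Reactants: 10 3-hydroxy-N-methoxy-N,2,2-trimethylpropanamide
Product: 11 N-methoxy-N,2,2-trimethyl-3-oxopropanamide
Conditions: Dess–Martin periodinane, CH2Cl2, 23 °C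
Reagents that add atoms: none
Why: Dess–Martin oxidation of the neopentyl primary alcohol gives the non‑enolisable aldehyde without touching the amide.

Step 6
Reactants: 7 1-(3,5-dimethoxy-1-methylcyclohexa-2,5-dien-1-yl)-2-hydroxyethan-1-one; 11 N-methoxy-N,2,2-trimethyl-3-oxopropanamide
Product: 12 (3S,4R)-5-(3,5-dimethoxy-1-methylcyclohexa-2,5-dien-1-yl)-3,4-dihydroxy-N-methoxy-N,2,2-trimethyl-5-oxopentanamide
Conditions: the appropriate ProPhenol enantiomer (10 mol %), Et2Zn (20 mol %), 4 Å molecular sieves, THF, −35 °C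
Reagents that add atoms: none
Why: The dinuclear zinc–ProPhenol catalyst forms the zinc enediolate of 7 and adds it to the non‑enolisable aldehyde through a chelated transition state (Trost direct asymmetric aldol of α‑hydroxy ketones), giving the syn diol with C‑7 and C‑8 set by the ligand (the enantiomer that gives (3S,4R)‑12 is chosen); the medium is basic, so the enol ethers survive.

Step 7
Reactants: 12 (3S,4R)-5-(3,5-dimethoxy-1-methylcyclohexa-2,5-dien-1-yl)-3,4-dihydroxy-N-methoxy-N,2,2-trimethyl-5-oxopentanamide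
Product: 13 5-(3,5-dimethoxy-1-methylcyclohexa-2,5-dien-1-yl)-3,4,5-trihydroxy-N-methoxy-N,2,2-trimethylpentanamide (3,4-syn and 4,5-anti; C-7, C-8, C-9 as in the target)
Conditions: Zn(BH4)2, Et2O, −30 °C; aq. NH4Cl
Reagents that add atoms: none
Why: Zinc chelates the ketone with the α‑hydroxyl and hydride enters anti to the C‑7 chain (chelation‑controlled 1,2‑reduction), which sets C‑9 anti to C‑8 and therefore anti to C‑7; the amide and enol ethers are not reduced.

Step 8
Reactants: 13 triol Weinreb amide; 14 triethylsilyl trifluoromethanesulfonate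
Product: 15 5-(3,5-dimethoxy-1-methylcyclohexa-2,5-dien-1-yl)-N-methoxy-N,2,2-trimethyl-3,4,5-tris(triethylsilyloxy)pentanamide (configuration as 13)
Conditions: Et3SiOTf (3.6 equiv), 2,6-lutidine, CH2Cl2, −78 → 0 °C
Reagents that add atoms: triethylsilyl trifluoromethanesulfonate, CC[Si](CC)(CC)OS(=O)(=O)C(F)(F)F
Why: The silyl triflate with a hindered pyridine base silylates all three hindered secondary alcohols under non‑acidic conditions (silyl ether protection), with no change at the stereocentres.

Step 9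
Reactants: 15 tris(triethylsilyl) Weinreb amide
Product: 16 5-(3,5-dimethoxy-1-methylcyclohexa-2,5-dien-1-yl)-2,2-dimethyl-3,4,5-tris(triethylsilyloxy)pentanal (configuration as 13)
Conditions: i-Bu2AlH, THF, −78 °C; aq. potassium sodium tartrate
Reagents that add atoms: none
Why: The Weinreb amide is reduced to its stable aluminium hemiaminal chelate, which releases the aldehyde only on neutral work‑up (Weinreb amide reduction).

Step 10
Reactants: 16 tris(triethylsilyloxy) aldehyde; 17 trimethylsilyl trifluoromethanesulfonate; 18 water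
Product: 20 bicyclic 5-hydroxy vinylogous ester (cis-fused six/seven ring system; C-3 ketone; C-1 methoxy enol ether; 5-OH cis to the 10-methyl group; 7,8,9-tris(triethylsilyloxy)), via C-5 trimethylsilyl ether dienyl bis(enol ether) 19 (not isolated)
Conditions: Me3SiOTf (1.2 equiv), 2,6-di-tert-butyl-4-methylpyridine, CH2Cl2 (0.005 M), −78 °C; then 0.5 M aq. oxalic acid, THF, 0 °C
Reagents that add atoms: water, O
Why: Proposed new method: the mirror‑symmetric bis(methyl enol ether) offers two diastereotopic nucleophilic carbons to the silyl‑activated neopentyl aldehyde, the tether enforces a cis‑fused seven‑membered ring, and cyclisation through the enol ether that leaves the bulky C‑9 silyloxy group on the convex face with the activated carbonyl oxygen pointing outward in an open transition state sets C‑10, C‑11 and C‑5 (5‑O cis to the 10‑methyl and to H‑11) in one event, after which the O‑methyl oxocarbenium ion loses H‑2 to the hindered base to give 19 and kinetic hydrolysis at the less hindered C‑3 terminus leaves the methoxy group on C‑1; the closest known reaction types are the group‑selective Prins and Mukaiyama aldol cyclisations of Birch‑derived cyclohexa‑1,4‑dienes and silyl‑triflate‑promoted additions of alkyl enol ethers to aldehydes.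

Step 11
Reactants: 20 bicyclic 5-hydroxy vinylogous ester; 21 methanesulfonyl chloride
Product: 22 bicyclic C-5 mesylate (otherwise as 20)
Conditions: MsCl, Et3N, CH2Cl2, −20 → 0 °C
Reagents that add atoms: methanesulfonyl chloride, CS(=O)(=O)Cl
Why: Sulfene‑type mesylation converts the hindered neopentyl secondary alcohol into the mesylate with retention at C‑5.

Step 12
Reactants: 22 bicyclic C-5 mesylate
Product: 23 1-methoxy-7,8,9-tris(triethylsilyloxy)longipin-1-en-3-one (tricyclic vinylogous ester with the longipinane cage)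
Conditions: LiN(i-Pr)2 (1.3 equiv), THF, −78 °C; then DMPU, −78 → 23 °C
Reagents that add atoms: none
Why: Kinetic α′‑deprotonation at C‑4 of the vinylogous ester (Stork–Danheiser enolate) and intramolecular SN2 displacement of the C‑5 mesylate with inversion close the cyclobutane, the enolate‑alkylation type used to close pinane and longipinane four‑membered rings; the cage fixes C‑4 and C‑5, and because C‑1 is an enol ether H‑11 is not α to a ketone, so base‑induced β‑elimination of the mesylate is suppressed.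

Step 13
Reactants: 23 tricyclic vinylogous ester; 4 methyllithium; 18 water
Product: 25 (4R,5S,7S,8R,9S,10R,11R)-7,8,9-trihydroxylongipin-2-en-1-one, via tertiary allylic carbinol 24 (not isolated)
Conditions: MeLi (3 equiv), THF, −78 → 0 °C; then 2 M aq. HCl, THF/MeOH, 23 °C
Reagents that add atoms: methyllithium, [Li]C; water, O
Why: MeLi adds 1,2 to the vinylogous ester carbonyl from the face next to the C‑5 bridge, and aqueous acid then ionises the tertiary allylic alcohol, hydrolyses the enol ether with allylic transposition to the 3‑methyl‑2‑en‑1‑one (Stork–Danheiser transposition) and cleaves the three silyl ethers; the transient carbinol centre is destroyed and no other stereocentre is touched.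

Step 14
Reactants: 25 (4R,5S,7S,8R,9S,10R,11R)-7,8,9-trihydroxylongipin-2-en-1-one; 26 angelic acid
Product: 27 (4R,5S,7S,8R,9S,10R,11R)-7,8,9-tris[(Z)-2-methylbut-2-enoyloxy]longipin-2-en-1-one (CNP0330079.1)
Conditions: angelic acid (9 equiv), 2,4,6-trichlorobenzoyl chloride, Et3N, toluene, 23 °C; then 25, toluene, 80 °C
Reagents that add atoms: angelic acid, C/C=C(/C)C(=O)O
Why: Angelic acid is activated as its 2,4,6‑trichlorobenzoyl mixed anhydride (Yamaguchi‑type esterification) and acylates the three secondary alcohols on heating without a nucleophilic amine catalyst, which avoids Z to E isomerisation to tiglate; the carbinol configurations are retained.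

## Compound list

1 | 3,5-dimethoxybenzoic acid | COc1cc(OC)cc(c1)C(=O)O | starting material
2 | iodomethane | CI | starting material
3 | 3,5-dimethoxy-1-methylcyclohexa-2,5-diene-1-carboxylic acid (achiral) | COC1=CC(C)(C(=O)O)C=C(OC)C1 | intermediate
4 | methyllithium | [Li]C | starting material
5 | 1-(3,5-dimethoxy-1-methylcyclohexa-2,5-dien-1-yl)ethan-1-one | COC1=CC(C)(C(C)=O)C=C(OC)C1 | intermediate
6 | 3-phenyl-2-(phenylsulfonyl)oxaziridine (Davis oxaziridine, racemic) | O=S(=O)(N1OC1c1ccccc1)c1ccccc1 | starting material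
7 | 1-(3,5-dimethoxy-1-methylcyclohexa-2,5-dien-1-yl)-2-hydroxyethan-1-one | COC1=CC(C)(C(=O)CO)C=C(OC)C1 | intermediate
8 | methyl 3-hydroxy-2,2-dimethylpropanoate | COC(=O)C(C)(C)CO | starting material
9 | N,O-dimethylhydroxylamine hydrochloride | Cl.CNOC | starting material
10 | 3-hydroxy-N-methoxy-N,2,2-trimethylpropanamide | CON(C)C(=O)C(C)(C)CO | intermediate
11 | N-methoxy-N,2,2-trimethyl-3-oxopropanamide | CON(C)C(=O)C(C)(C)C=O | intermediate
12 | (3S,4R)-5-(3,5-dimethoxy-1-methylcyclohexa-2,5-dien-1-yl)-3,4-dihydroxy-N-methoxy-N,2,2-trimethyl-5-oxopentanamide (syn diol; C-7, C-8 as in target) | COC1=CC(C)(C=C(OC)C1)C(=O)[C@H](O)[C@@H](O)C(C)(C)C(=O)N(C)OC | intermediate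
13 | 5-(3,5-dimethoxy-1-methylcyclohexa-2,5-dien-1-yl)-3,4,5-trihydroxy-N-methoxy-N,2,2-trimethylpentanamide (3,4-syn, 4,5-anti; C-7, C-8, C-9 as in target) | COC1=CC(C)(C=C(OC)C1)[C@H](O)[C@H](O)[C@@H](O)C(C)(C)C(=O)N(C)OC | intermediate
14 | triethylsilyl trifluoromethanesulfonate | CC[Si](CC)(CC)OS(=O)(=O)C(F)(F)F | starting material
15 | tris(triethylsilyl) ether of 13 | COC1=CC(C)(C=C(OC)C1)[C@H](O[Si](CC)(CC)CC)[C@H](O[Si](CC)(CC)CC)[C@@H](O[Si](CC)(CC)CC)C(C)(C)C(=O)N(C)OC | intermediate
16 | 5-(3,5-dimethoxy-1-methylcyclohexa-2,5-dien-1-yl)-2,2-dimethyl-3,4,5-tris(triethylsilyloxy)pentanal (configuration as 13) | COC1=CC(C)(C=C(OC)C1)[C@H](O[Si](CC)(CC)CC)[C@H](O[Si](CC)(CC)CC)[C@@H](O[Si](CC)(CC)CC)C(C)(C)C=O | intermediate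
17 | trimethylsilyl trifluoromethanesulfonate | C[Si](C)(C)OS(=O)(=O)C(F)(F)F | starting material
18 | water | O | starting material
19 | cis-fused bicyclic 1,3-dimethoxy-1,3-diene (C-1(OMe)=C-2–C-3(OMe)=C-4) with C-5 trimethylsilyloxy and 7,8,9-tris(triethylsilyloxy) groups; 5-O cis to 10-Me and H-11 | CC[Si](CC)(CC)O[C@@H]1[C@@H](O[Si](CC)(CC)CC)C(C)(C)[C@H](O[Si](C)(C)C)[C@H]2C(OC)=CC(OC)=C[C@@]2(C)[C@@H]1O[Si](CC)(CC)CC | intermediate
20 | cis-fused bicyclic hydroxy vinylogous ester: C-3 ketone, C-1 methoxy enol ether, C-5 OH on C-5 attached to C-11, 5-OH cis to 10-Me and H-11, 7,8,9-tris(triethylsilyloxy) | CC[Si](CC)(CC)O[C@@H]1[C@@H](O[Si](CC)(CC)CC)C(C)(C)[C@H](O)[C@H]2C(OC)=CC(=O)C[C@@]2(C)[C@@H]1O[Si](CC)(CC)CC | intermediate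
21 | methanesulfonyl chloride | CS(=O)(=O)Cl | starting material
22 | C-5 methanesulfonate of 20 | CC[Si](CC)(CC)O[C@@H]1[C@@H](O[Si](CC)(CC)CC)C(C)(C)[C@H](OS(C)(=O)=O)[C@H]2C(OC)=CC(=O)C[C@@]2(C)[C@@H]1O[Si](CC)(CC)CC | intermediate
23 | 1-methoxy-7,8,9-tris(triethylsilyloxy)longipin-1-en-3-one (cage stereocentres as in target) | CC[Si](CC)(CC)O[C@@H]1[C@@H](O[Si](CC)(CC)CC)C(C)(C)[C@@H]2[C@H]3C(OC)=CC(=O)[C@@H]2[C@@]3(C)[C@@H]1O[Si](CC)(CC)CC | intermediate
24 | 1-methoxy-3-methyl-7,8,9-tris(triethylsilyloxy)longipin-1-en-3-ol (3-OH on the face of the C-10 bridge) | CC[Si](CC)(CC)O[C@@H]1[C@@H](O[Si](CC)(CC)CC)C(C)(C)[C@@H]2[C@H]3C(OC)=C[C@](C)(O)[C@@H]2[C@@]3(C)[C@@H]1O[Si](CC)(CC)CC | intermediate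
25 | (4R,5S,7S,8R,9S,10R,11R)-7,8,9-trihydroxylongipin-2-en-1-one | O[C@@H]1[C@@H](O)C(C)(C)[C@@H]2[C@H]3C(=O)C=C(C)[C@@H]2[C@@]3(C)[C@@H]1O | intermediate
26 | angelic acid, (Z)-2-methylbut-2-enoic acid | C/C=C(/C)C(=O)O | starting material
27 | (4R,5S,7S,8R,9S,10R,11R)-7,8,9-tris[(Z)-2-methylbut-2-enoyloxy]longipin-2-en-1-one (CNP0330079.1) | C/C=C(/C)C(=O)O[C@@H]1[C@@H](OC(=O)/C(C)=C\C)C(C)(C)[C@@H]2[C@H]3C(=O)C=C(C)[C@@H]2[C@@]3(C)[C@@H]1OC(=O)/C(C)=C\C | target

## Step count and risks

Total steps: 14. Longest linear sequence: 12 steps (1 → 3 → 5 → 7 → 12 → 13 → 15 → 16 → 20 → 22 → 23 → 25 → 27); steps 4 and 5 are a two‑step side branch to aldehyde 11.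

**Risk 1, step 10.** Three selectivities must go right in one operation: which diastereotopic enol ether attacks, the C‑5 carbinol configuration, and the regiochemistry of the enol ether hydrolysis. The fallback replaces group selection by regiospecific enolate chemistry; it sets out from 16 and returns at 25.
- One enol ether of 16 is hydrolysed (1 equiv water, catalytic pyridinium p‑toluenesulfonate) to the two C‑10‑epimeric vinylogous esters. The epimer with the ketone at C‑3 and the methoxy group at C‑1, keto aldehyde F1, is separated; the other epimer is recycled by acid‑catalysed methanol exchange.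
- LiN(i‑Pr)2 gives the α′‑enolate, which can only close onto the aldehyde from C‑4, giving aldol F2.
- MeLi, then oxalic acid, gives the 3‑methyl enone alcohol F3 with the silyl ethers kept.
- MsCl/Et3N gives mesylate F4.
- LiN(i‑Pr)2 forms the enone α′‑enolate at C‑11, which has no leaving group β to it and closes onto C‑5 to give tris(triethylsilyl) enone F5.
- HCl in MeOH removes the silyl groups and rejoins the route at 25.

**Risk 2, step 12.** The SN2 closure is at a neopentyl secondary centre, and proton transfer to the extended dienolate could expel the mesylate. The fallback closes the ring photochemically; it sets out from 20 and returns at 23.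
- Dess–Martin periodinane oxidises 20 to the C‑5 ketone F6.
- Irradiation (λ > 300 nm, benzene) gives a Norrish–Yang cyclisation: the excited C‑5 carbonyl abstracts hydrogen from C‑4 through a six‑membered transition state and the biradical closes to the cage cyclobutanol F7. This also removes any dependence on the C‑5 carbinol configuration from step 10.
- KH, CS2 and MeI give xanthate F8.
- Bu3SnH/AIBN (Barton–McCombie) delivers 23; the hydrogen can only enter the one open position on C‑5.

**Risk 3, step 14.** Three hindered secondary alcohols must be acylated, and angelates isomerise easily to tiglates. The fallback builds the Z‑alkenes on the ester instead; it sets out from 25 and returns at 27.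
- Triol 25 is esterified with 2‑(diphenoxyphosphoryl)propanoic acid (N,N′‑dicyclohexylcarbodiimide, DMAP) to tris(phosphonopropionate) F9.
- A threefold Z‑selective Horner–Wadsworth–Emmons reaction of the diaryl phosphonate (NaH, acetaldehyde, THF, −78 °C, Ando conditions) forms the three angelate double bonds and gives 27.

## Further compounds

F1 | step 10 | vinylogous ester aldehyde: 3-(5-methoxy-1-methyl-3-oxocyclohex-4-en-1-yl) chain as in 16, C-3 ketone and C-1 methoxy, C-10 as in target | COC1=CC(=O)C[C@](C)(C1)[C@H](O[Si](CC)(CC)CC)[C@H](O[Si](CC)(CC)CC)[C@@H](O[Si](CC)(CC)CC)C(C)(C)C=O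
F2 | step 10 | cis-fused bicyclic aldol with C-5 attached to C-4, C-3 ketone, C-1 methoxy enol ether, 7,8,9-tris(triethylsilyloxy) | CC[Si](CC)(CC)O[C@@H]1[C@@H](O[Si](CC)(CC)CC)C(C)(C)[C@@H](O)[C@@H]2C(=O)C=C(OC)C[C@]2(C)[C@@H]1O[Si](CC)(CC)CC
F3 | step 10 | bicyclic 3-methyl-2-en-1-one with C-5 hydroxyl on the carbon attached to C-4, 7,8,9-tris(triethylsilyloxy) | CC[Si](CC)(CC)O[C@@H]1[C@@H](O[Si](CC)(CC)CC)C(C)(C)[C@@H](O)[C@@H]2C(C)=CC(=O)C[C@]2(C)[C@@H]1O[Si](CC)(CC)CC
F4 | step 10 | C-5 methanesulfonate of F3 | CC[Si](CC)(CC)O[C@@H]1[C@@H](O[Si](CC)(CC)CC)C(C)(C)[C@@H](OS(C)(=O)=O)[C@@H]2C(C)=CC(=O)C[C@]2(C)[C@@H]1O[Si](CC)(CC)CC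
F5 | step 10 | 7,8,9-tris(triethylsilyloxy)longipin-2-en-1-one | CC[Si](CC)(CC)O[C@@H]1[C@@H](O[Si](CC)(CC)CC)C(C)(C)[C@@H]2[C@H]3C(=O)C=C(C)[C@@H]2[C@@]3(C)[C@@H]1O[Si](CC)(CC)CC
F6 | step 12 | C-5 ketone of 20 | CC[Si](CC)(CC)O[C@@H]1[C@@H](O[Si](CC)(CC)CC)C(C)(C)C(=O)[C@H]2C(OC)=CC(=O)C[C@@]2(C)[C@@H]1O[Si](CC)(CC)CC
F7 | step 12 | 5-hydroxy-1-methoxy-7,8,9-tris(triethylsilyloxy)longipin-1-en-3-one | CC[Si](CC)(CC)O[C@@H]1[C@@H](O[Si](CC)(CC)CC)C(C)(C)[C@]2(O)[C@H]3C(OC)=CC(=O)[C@@H]2[C@@]3(C)[C@@H]1O[Si](CC)(CC)CC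
F8 | step 12 | O-(C-5) S-methyl dithiocarbonate of F7 | CC[Si](CC)(CC)O[C@@H]1[C@@H](O[Si](CC)(CC)CC)C(C)(C)[C@]2(OC(=S)SC)[C@H]3C(OC)=CC(=O)[C@@H]2[C@@]3(C)[C@@H]1O[Si](CC)(CC)CC
F9 | step 14 | 7,8,9-tris[2-(diphenoxyphosphoryl)propanoyloxy]longipin-2-en-1-one (mixture at the three phosphonate α-carbons) | CC(P(=O)(Oc4ccccc4)Oc5ccccc5)C(=O)O[C@@H]1[C@@H](OC(=O)C(C)P(=O)(Oc6ccccc6)Oc7ccccc7)C(C)(C)[C@@H]2[C@H]3C(=O)C=C(C)[C@@H]2[C@@]3(C)[C@@H]1OC(=O)C(C)P(=O)(Oc8ccccc8)Oc9ccccc9
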